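The product of this flask comes from two couplings running side by side, and the question is how much of it ends up left-handed.

in all of them: free catalyst 10 mM

| charge | left-handed substrate | right-handed substrate | solid reagent | racemization catalyst | remark | time |
|---|---|---|---|---|---|---|
| blue | 0.050 M | 0.050 M | 0.25 M | 65 µM | run made earlier |  |
| ochre | 0.075 M | 0.075 M | 0.25 M | 65 µM | run made earlier |  |
| violet | 0.10 M | 0.10 M | 0.25 M | 98 µM | run made earlier |  |
| flask | 0.10 M | 0.10 M | 0.250 M | 65 µM |  | 10 d |
- blue (time / d: left-handed product / %, right-handed product / %): 0.625: 11.5, 7.8; 2.08: 33.4, 22.1; 4.00: 45.6, 32.6; 6.00: 53.9, 37.0; 8.00: 57.1, 40.7
- ochre (time / d: left-handed product / %, right-handed product / %): 0.625: 11.3, 7.7; 1.25: 23.0, 15.5; 2.50: 38.7, 23.5; 4.00: 47.6, 33.0; 8.00: 58.5, 38.0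
- violet (time / d: left-handed product / %, right-handed product / %): 1.67: 26.4, 18.8; 3.00: 43.1, 28.7; 5.00: 50.7, 34.2; 6.00: 52.6, 34.1; 8.00: 56.1, 37.7

(readings scatter by 1 percentage point)
- free catalyst is single-handed; left-handed substrate and right-handed substrate are mirror images of each other, charged as a racemate, each of them at the stated concentration
- solid reagent is a solid; its amount is given per volume of the solution
- on the list of suspects stand: coupling partner + free catalyst + left-handed substrate -> free catalyst + left-handed product; coupling partner + free catalyst + right-handed substrate -> free catalyst + right-handed product; left-handed substrate + racemization catalyst <-> right-handed substrate + racemization catalyst; coupling partner -> decomposition product; solid reagent <-> coupling partner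
- at the start none of the solid reagent is in solution
- an excess is the difference of the two amounts in percent of their sum
- an excess is below zero if the other one leads
- left-handed product and right-handed product together, in percent of the left-handed substrate and right-handed substrate charged together, at 10 d
- excess of left-handed product over right-handed product in the product at 10 d
- whether the exchange between left-handed substrate and right-handed substrate keeps pace with the reaction: how far the product's excess at 10 d gets from its value without exchange to its value with instant exchange (above 80% keeps pace, below 20% hardly takes part, else lags behind)

Turn the substrate charge first. By hand, more substrate on the same solid should slow the percent curve, but at 4.00 d the blue run holds 78.2% and the ochre run 80.6%. So I read the coupling as pseudo-first-order in substrate, and the ochre run gives 0.389 d⁻¹, a coupling half-life of 1.78 d.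

Turn the solid next. The flask's substrates need 0.200 M, less than the 0.250 M of solid, so the solid covers them by amount, but that does not show that the partner's level holds once the solid has dissolved. With the level held, the first-order line reaches 98.0% at 10 d, and that is my reckoning on that condition.

Turn the racemization catalyst last. By hand it lifts the product's excess toward its instant-exchange limit. Coupling tilts the substrate pool and exchange wears the tilt down, so call the coupling half-life over the exchange's relaxation half-life the exchange number. Near full conversion, the excess gets the share of the way given by that number over one plus itself. Above 80% the number must exceed 4.00, so the relaxation half-life must stay under the pace time 0.445 d.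

The runs can't place this flask by that line. The product's excess at 8.00 d in the blue and ochre runs, both with 65 µM of racemization catalyst, reads 19.0%. The selectivity factor, from the logarithms of what is left of each substrate, reads 1.54 from the first points and 1.66 from the ochre run's second. That makes the share 89.8% or 76.5%, which straddles the line, so my reckoning leaves the pace open.

The forecast says 96%, 18.5% and keeps pace, holding that “exchange is fast”.

The flask gives 96.5% and 18.4%, and the exchange lags behind, at 72% of the way.

    coupling partner + free catalyst + left-handed substrate → free catalyst + left-handed product (k = 23.0 L² mol⁻² h⁻¹)
    coupling partner + free catalyst + right-handed substrate → free catalyst + right-handed product (k = 14.0 L² mol⁻² h⁻¹)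
    left-handed substrate + racemization catalyst ⇌ right-handed substrate + racemization catalyst, rate k3*[racemization catalyst]*[left-handed substrate] forward; the back reaction follows from the equilibrium constant (k = 360 L mol⁻¹ h⁻¹)
    coupling partner → decomposition product (k = 4.30 × 10⁻⁵ h⁻¹)
    solid reagent ⇌ coupling partner, rate k5*(cs5 - [coupling partner]) while solid is left; crystals form when [coupling partner] > cs5 (solubility = 0.0990 M, k = 0.370 h⁻¹)

In this flask the exchange relaxes with a half-life of 0.617 d, longer than the pace time of 0.445 d, which makes the exchange number 2.89 and the rule's share 74.3%. The neighbour with 2.6 × 10⁻⁴ M of racemization catalyst, by the same rule, has a half-life of 0.154 d, under the pace time, and a share of 92.0%, and its product's excess stands at 22.5%.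

All runs are calculated for substances that don't exist; noise was put on by code.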